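The upper unit's ring A aryl ether is the feature the key step exploits: its atoms C4a=C8a–O1 together with C2 of ring C act as a cationic 2-oxadiene, and C3–C4 come from a cis-enediol two-carbon unit. One AgOSO2CF3-triggered formal [4+2] (oxa-Povarov) reaction forms C2–C3 and C4a–C4, sets the 2,3-cis (2R,3R) centres under auxiliary control and leaves a provisional oxygen at C4. Its precursors are an acyclic O,S-acetal of 4-benzyloxybenzaldehyde with 2,3-bis(benzyloxy)phenol and a chiral (Z)-2-alkoxyvinyl acetate. The adduct is used twice: as C4 electrophile (upper unit) and, after C4 acetoxylation, as C6 nucleophile (lower unit), which gives the 4β→6 bond.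

Key step: step 7

Remarks: Flavan numbering is used (O1, C2, C3, C4, C4a, C5 to C8, C8a; ring A benzo ring, ring B 2-aryl ring, ring C pyran ring); α is the face that carries the 2-aryl group. The enantiomer of the auxiliary alcohol 9 needed for step 7 is chosen by trial; the two are equally available and would be used with identical steps. Compounds 1, 4, 5, 9, 10 and 18 are taken as commercial. The dioxolanylium cation that carries the C4 reactivity in steps 8, 9 and 10 forms in each step as a different salt, and each salt is numbered separately.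

Step 1
Reactants: 1 2,3-bis(benzyloxy)benzaldehyde
Product: 3 2,3-bis(benzyloxy)phenol, via aryl formate 2 (not isolated)
Conditions: mCPBA, CH2Cl2, 0 °C to rt; aqueous NaHCO3 wash; then K2CO3 (cat.), MeOH, rt
Reagents that add atoms: mCPBA (3-chloroperoxybenzoic acid), OOC(=O)c1cccc(Cl)c1
Why: Baeyer–Villiger (Dakin-type) oxidation in which the electron-rich aryl group migrates, followed by methanolysis of the formate, should give the phenol whose oxygen becomes O1 and whose free ortho carbon becomes C4a.

Step 2
Reactants: 4 4-(benzyloxy)benzyl chloride; 5 thiophenol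
Product: 6 4-(benzyloxy)benzyl phenyl sulfide
Conditions: K2CO3, acetone, rt
Reagents that add atoms: none
Why: SN2 thioetherification of a reactive benzylic chloride by the thiolate.

Step 3
Reactants: 6 4-(benzyloxy)benzyl phenyl sulfide; 3 2,3-bis(benzyloxy)phenol
Product: 8 1,2-bis(benzyloxy)-3-{[4-(benzyloxy)phenyl](phenylsulfanyl)methoxy}benzene (racemic O,S-acetal), via chloro sulfide 7 (not isolated)
Conditions: N-chlorosuccinimide, CH2Cl2, 0 °C; then added to 3, Cs2CO3, DMF, 0 °C to rt
Reagents that add atoms: none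
Why: α-Chlorination of the benzylic sulfide (Pummerer-type, through the chlorosulfonium ion) and SN1-type O-alkylation of the caesium phenoxide by the thionium ion should give an O,S-acetal whose only leaving group towards thiophilic AgOSO2CF3 is sulfur.

Step 4
Reactants: 9 trans-2-phenylcyclohexanol; 10 allyl bromide
Product: 11 allyl trans-2-phenylcyclohexyl ether
Conditions: NaH, THF/DMF, 0 °C to rt
Reagents that add atoms: none
Why: Williamson etherification that leaves both stereocentres of the auxiliary untouched.

Step 5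
Reactants: 11 allyl trans-2-phenylcyclohexyl ether
Product: 13 2-[(trans-2-phenylcyclohexyl)oxy]acetaldehyde, via ozonide 12 (not isolated)
Conditions: O3, CH2Cl2, −78 °C; then Me2S, −78 °C to rt
Reagents that add atoms: ozone, [O-][O+]=O
Why: Ozonolysis of the terminal alkene with reductive work-up, the phenyl ring being inert at −78 °C under controlled ozone dosage.

Step 6
Reactants: 13 2-[(trans-2-phenylcyclohexyl)oxy]acetaldehyde
Product: 15 (Z)-2-[(trans-2-phenylcyclohexyl)oxy]ethenyl acetate, via potassium enolate 14 (not isolated)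
Conditions: KN(SiMe3)2, THF, −78 °C (aldehyde added to base); then Ac2O
Reagents that add atoms: acetic anhydride, CC(=O)OC(C)=O
Why: O-acylation of the potassium-chelated Z enolate of the α-alkoxy aldehyde should give the Z enol acetate, in which the ether oxygen is the stronger donor.

Step 7
Reactants: 8 racemic O,S-acetal; 15 (Z)-2-[(trans-2-phenylcyclohexyl)oxy]ethenyl acetate, as the enantiomer that leads to the (2R,3R) flavan series
Product: 17 (2R,3R,4R)-7,8-bis(benzyloxy)-2-[4-(benzyloxy)phenyl]-4-[(trans-2-phenylcyclohexyl)oxy]chroman-3-yl acetate (all-cis), via oxocarbenium triflate 16 (not isolated)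
Conditions: AgOSO2CF3 (1.3 equiv), 2,6-di-tert-butyl-4-methylpyridine (1.5 equiv), 15 (1.5 equiv), 4 Å MS, CH2Cl2, −78 °C to −20 °C
Reagents that add atoms: none
Why: AgOSO2CF3 removes thiophenolate from 8 and unveils the E-configured O-aryl oxocarbenium ion 16, a cationic 2-oxadiene (C4a=C8a–O1+=C2) that can only form by loss of sulfur. The acetoxy-bearing carbon of 15 (future C3, β to the donor ether oxygen) adds to C2 in a Prins-type event, and the alkoxycarbenium ion thus formed at C4 is captured by C4a of ring A (para to the C7 ether) in a Friedel–Crafts closure, 6-exo-trig with respect to the C4=O+ bond, that makes ring C, the proton going to the hindered pyridine. The closest known reaction type is the oxa-Povarov reaction (Lewis-acid-mediated formal inverse-electron-demand [4+2] cycloaddition of O-aryl oxocarbenium ions with alkenes), run here with a chiral (Z)-2-acyloxyvinyl ether of the kind used in Lewis-acid [4+2] reactions of cationic heterodienes. C3 is controlled by the auxiliary (in the s-trans enol ether the phenyl group of the 2-phenylcyclohexyl ether stacks over one π face, so C2 bonds to the open face); C2 is controlled by the endo arrangement, which keeps both oxygens of the Z alkene under the oxadiene and places the outward 4-benzyloxyphenyl group cis to the C3 acetate (2,3-cis); C4 follows from the Z geometry but is provisional and is reset in step 8. The step needs regioselectivity (secured by the donor alkoxy group on the carbon that becomes C4), site selectivity of ring closure (C4a is the only free ortho carbon of the aryl ether) and face selectivity (auxiliary), and it tolerates rotation of the C4 cation because C4 is reset later.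

Step 8
Reactants: 17 all-cis adduct; 18 benzyl mercaptan
Product: 20 (2R,3S,4S)-4-(benzylsulfanyl)-7,8-bis(benzyloxy)-2-[4-(benzyloxy)phenyl]chroman-3-yl acetate (2,3-cis-3,4-trans), via acetoxonium alkoxytrifluoroborate 19 (not isolated)
Conditions: BF3·OEt2 (cat.), CH2Cl2, −40 °C to 0 °C
Reagents that add atoms: none
Why: Lewis-acid thiolysis in which BF3 binds the auxiliary ether oxygen and the benzylic C4–O bond (ortho to O1, para to the C7 ether) ionises; the 3α-acetate closes the cis-fused dioxolanylium ion, paired in 19 with the departing alkoxytrifluoroborate, and the thiol opens it at C4 from the β face, which should set 3,4-trans, while proton transfer to the borate returns BF3 and the auxiliary alcohol 9 for reuse.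

Step 9
Reactants: 20 4β-benzylsulfanyl 3-acetate
Product: 22 (2R,3S,4S)-7,8-bis(benzyloxy)-2-[4-(benzyloxy)phenyl]chromane-3,4-diyl diacetate (2,3-cis-3,4-trans), via acetoxonium triflate 21 (not isolated)
Conditions: AgOSO2CF3, NaOAc, anhydrous AcOH/CH2Cl2, 0 °C
Reagents that add atoms: sodium acetate, CC(=O)[O-].[Na+]
Why: Thiophilic activation of the benzylic C4–S bond by AgOSO2CF3 with anchimeric help from the anti 3α-acetate gives the dioxolanylium triflate 21, which acetate should open at C4 with inversion under anhydrous conditions (Prévost-type trans-diester formation), installing the lower-unit 4β oxygen as an acetate that is inert to AgBF4.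

Step 10
Reactants: 20 4β-benzylsulfanyl 3-acetate; 22 3,4-trans diacetate
Product: 24 hexa-O-benzyl tri-O-acetyl epioritin-(4β→6)-epioritin-4β-ol, via acetoxonium tetrafluoroborate 23 (not isolated)
Conditions: AgBF4, 2,6-di-tert-butyl-4-methylpyridine, 4 Å MS, CH2Cl2, −20 °C to 0 °C; 20 added slowly to 22 (3 equiv, excess recovered)
Reagents that add atoms: none
Why: AgBF4-promoted Friedel–Crafts flavanylation in which 20 is ionised to the dioxolanylium tetrafluoroborate 23 and C6 of 22 (ortho to the C7 ether, para to O1, the only doubly activated free position) attacks C4 from the β face, anti to the 3α-acetoxy bridge, which should give the 4β→6 bond with upper 3,4-trans geometry while the 4-acetoxy group of 22 stays inert to the soft Lewis acid.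

Step 11
Reactants: 24 hexa-O-benzyl tri-O-acetyl dimer
Product: 25 hexa-O-benzyl epioritin-(4β→6)-epioritin-4β-ol
Conditions: K2CO3 (cat.), MeOH/THF, rt
Reagents that add atoms: none
Why: Zemplén-type transesterification should remove the three acetates by acyl–oxygen cleavage, so the configurations at C3 and at the lower C4 are retained.

Step 12
Reactants: 25 hexa-O-benzyl dimer triol
Product: 26 epioritin-(4β→6)-epioritin-4β-ol (target)
Conditions: H2 (1 atm), Pd(OH)2/C, THF/MeOH, rt, stopped at full debenzylation
Reagents that add atoms: none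
Why: Hydrogenolysis of the six aryl benzyl ethers under neutral conditions, in which the secondary benzylic C4–OH of the lower unit and the interflavan bond are expected to persist.

Compound list
1 | 2,3-bis(benzyloxy)benzaldehyde | O=Cc1cccc(OCc2ccccc2)c1OCc1ccccc1 | starting material
2 | 2,3-bis(benzyloxy)phenyl formate | O=COc1cccc(OCc2ccccc2)c1OCc1ccccc1 | intermediate
3 | 2,3-bis(benzyloxy)phenol | Oc1cccc(OCc2ccccc2)c1OCc1ccccc1 | intermediate
4 | 4-(benzyloxy)benzyl chloride | ClCc1ccc(OCc2ccccc2)cc1 | starting material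
5 | thiophenol | Sc1ccccc1 | starting material
6 | 4-(benzyloxy)benzyl phenyl sulfide | c1ccc(SCc2ccc(OCc3ccccc3)cc2)cc1 | intermediate
7 | [4-(benzyloxy)phenyl](chloro)methyl phenyl sulfide (racemic) | ClC(Sc1ccccc1)c1ccc(OCc2ccccc2)cc1 | intermediate
8 | 1,2-bis(benzyloxy)-3-{[4-(benzyloxy)phenyl](phenylsulfanyl)methoxy}benzene (racemic O,S-acetal) | c1ccc(SC(Oc2cccc(OCc3ccccc3)c2OCc2ccccc2)c2ccc(OCc3ccccc3)cc2)cc1 | intermediate
9 | trans-2-phenylcyclohexanol (one enantiomer; the structures of 9, 11 to 15, 17 and 19 do not show the hand of the auxiliary) | OC1CCCCC1c1ccccc1 | starting material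
10 | allyl bromide | C=CCBr | starting material
11 | allyl trans-2-phenylcyclohexyl ether | C=CCOC1CCCCC1c1ccccc1 | intermediate
12 | 3-{[(trans-2-phenylcyclohexyl)oxy]methyl}-1,2,4-trioxolane (ozonide, either configuration at C3) | O1OC(COC2CCCCC2c2ccccc2)OC1 | intermediate
13 | 2-[(trans-2-phenylcyclohexyl)oxy]acetaldehyde | O=CCOC1CCCCC1c1ccccc1 | intermediate
14 | potassium (Z)-2-[(trans-2-phenylcyclohexyl)oxy]ethenolate | [K+].[O-]/C=C\OC1CCCCC1c1ccccc1 | intermediate
15 | (Z)-2-[(trans-2-phenylcyclohexyl)oxy]ethenyl acetate | CC(=O)O/C=C\OC1CCCCC1c1ccccc1 | intermediate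
16 | (E)-[2,3-bis(benzyloxy)phenyl][4-(benzyloxy)benzylidene]oxonium trifluoromethanesulfonate | c1ccccc1COc1ccc(/C=[O+]/c2cccc(OCc3ccccc3)c2OCc2ccccc2)cc1.[O-]S(=O)(=O)C(F)(F)F | intermediate
17 | (2R,3R,4R)-7,8-bis(benzyloxy)-2-[4-(benzyloxy)phenyl]-4-[(trans-2-phenylcyclohexyl)oxy]chroman-3-yl acetate (2α-aryl, 3α-OAc, 4α-OR, all-cis) | c1ccc(COc2ccc([C@H]3Oc4c(ccc(OCc5ccccc5)c4OCc4ccccc4)[C@@H](OC4CCCCC4c4ccccc4)[C@H]3OC(C)=O)cc2)cc1 | intermediate
18 | benzyl mercaptan (phenylmethanethiol) | SCc1ccccc1 | starting material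
19 | acetoxonium alkoxytrifluoroborate: (2R)-7,8-bis(benzyloxy)-2-[4-(benzyloxy)phenyl]chroman carrying a 2-methyl-1,3-dioxolan-2-ylium ring cis-fused through O3 and O4 on the α face, as its trifluoro[(trans-2-phenylcyclohexyl)oxy]borate salt | c1ccc(COc2ccc([C@H]3Oc4c(ccc(OCc5ccccc5)c4OCc4ccccc4)[C@H]6[O+]=C(C)O[C@@H]36)cc2)cc1.F[B-](F)(F)OC1CCCCC1c1ccccc1 | intermediate
20 | (2R,3S,4S)-4-(benzylsulfanyl)-7,8-bis(benzyloxy)-2-[4-(benzyloxy)phenyl]chroman-3-yl acetate (2α-aryl, 3α-OAc, 4β-SBn) | c1ccc(COc2ccc([C@H]3Oc4c(ccc(OCc5ccccc5)c4OCc4ccccc4)[C@H](SCc4ccccc4)[C@H]3OC(C)=O)cc2)cc1 | intermediate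
21 | acetoxonium triflate: the same α-face cis-fused 2-methyl-1,3-dioxolan-2-ylium cation as in 19, as its trifluoromethanesulfonate salt | c1ccc(COc2ccc([C@H]3Oc4c(ccc(OCc5ccccc5)c4OCc4ccccc4)[C@H]6[O+]=C(C)O[C@@H]36)cc2)cc1.[O-]S(=O)(=O)C(F)(F)F | intermediate
22 | (2R,3S,4S)-7,8-bis(benzyloxy)-2-[4-(benzyloxy)phenyl]chromane-3,4-diyl diacetate (2α-aryl, 3α-OAc, 4β-OAc) | c1ccc(COc2ccc([C@H]3Oc4c(ccc(OCc5ccccc5)c4OCc4ccccc4)[C@H](OC(C)=O)[C@H]3OC(C)=O)cc2)cc1 | intermediate
23 | acetoxonium tetrafluoroborate: the same α-face cis-fused 2-methyl-1,3-dioxolan-2-ylium cation as in 19, as its tetrafluoroborate salt | c1ccc(COc2ccc([C@H]3Oc4c(ccc(OCc5ccccc5)c4OCc4ccccc4)[C@H]6[O+]=C(C)O[C@@H]36)cc2)cc1.F[B-](F)(F)F | intermediate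
24 | hexa-O-benzyl tri-O-acetyl epioritin-(4β→6)-epioritin-4β-ol (benzyl ethers on all six phenolic oxygens; acetates on upper O3, lower O3 and lower O4; configuration as in 26) | c1ccccc1COc1ccc([C@H]2Oc3c(ccc(OCc5ccccc5)c3OCc3ccccc3)[C@H](c3cc4c(c(OCc5ccccc5)c3OCc3ccccc3)O[C@H](c3ccc(OCc5ccccc5)cc3)[C@H](OC(C)=O)[C@H]4OC(C)=O)[C@H]2OC(C)=O)cc1 | intermediate
25 | hexa-O-benzyl epioritin-(4β→6)-epioritin-4β-ol (upper 3-OH, lower 3-OH and lower 4β-OH free; configuration as in 26) | c1ccccc1COc1ccc([C@H]2Oc3c(ccc(OCc5ccccc5)c3OCc3ccccc3)[C@H](c3cc4c(c(OCc5ccccc5)c3OCc3ccccc3)O[C@H](c3ccc(OCc5ccccc5)cc3)[C@H](O)[C@H]4O)[C@H]2O)cc1 | intermediate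
26 | epioritin-(4β→6)-epioritin-4β-ol, (2R,3R,4S)-2-(4-hydroxyphenyl)-4-[(2R,3R,4S)-3,4,7,8-tetrahydroxy-2-(4-hydroxyphenyl)chroman-6-yl]chromane-3,7,8-triol | Oc1ccc([C@H]2Oc3c(ccc(O)c3O)[C@H](c3cc4c(c(O)c3O)O[C@H](c3ccc(O)cc3)[C@H](O)[C@H]4O)[C@H]2O)cc1 | target

Total step count: 12 steps.
Longest linear sequence: 9 steps (steps 4 to 12, from alcohol 9).

Steps most likely to fail

1. Step 7. The process at risk is π-face discrimination in the C2–C3 bond-forming event, which may be too weak, together with erosion of endo control; either would give diastereomeric adducts. The fallback replaces auxiliary induction by a resolution through the C4 leaving group and sets out from 8. Commercial benzyloxyacetaldehyde is converted as in step 6 into (Z)-2-(benzyloxy)ethenyl acetate F1, and the same AgOSO2CF3-triggered [4+2] reaction with 8 should give the racemic all-cis adduct rac-(2R,3R,4R)-4,7,8-tris(benzyloxy)-2-[4-(benzyloxy)phenyl]chroman-3-yl acetate F2. Thiolysis of F2 under the conditions of step 8 with enantiopure methyl N-acetyl-L-cysteinate should give two diastereomeric 4β-thioethers, to be separated by chromatography or crystallisation. The thioether with the (2R,3S,4S) flavan core F3 is kept and its (2S,3R,4R) diastereomer F4 is set aside. F3 takes the place of 20 in steps 9 and 10, so the route is rejoined at 22 and 24.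

2. Step 10. The process at risk is slow capture of the C4 cation by the weakly nucleophilic pyrogallol-type ring A under irreversible AgBF4 activation, so that trapping by heteroatoms and self-condensation of 20 through its own C6 compete. The fallback exchanges the roles of the hard and soft leaving groups and sets out from 17 and 20. Compound 17 is ionised with catalytic Me3SiOSO2CF3 in CH2Cl2 at −78 °C in the presence of excess 20, whose thioether is inert to the hard Lewis acid; the dioxolanylium cation, formed here as its triflate 21, should be captured by C6 of 20 under reversible conditions. This should give the dimer F5, the analogue of 24 with a 4β-benzylsulfanyl group in the lower unit. AgOSO2CF3/NaOAc in AcOH/CH2Cl2 (as in step 9) then exchanges that sulfur for the 4β-acetate, and the route is rejoined at 24.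

3. Step 3. The process at risk is C-alkylation of the ambident phenoxide by the thionium ion, or decomposition of the labile chloro sulfide 7 before it is trapped. The fallback uses an O,O-acetal in place of the O,S-acetal and sets out from 3 and commercial 4-(benzyloxy)benzaldehyde. Trimethyl orthoformate with catalytic p-toluenesulfonic acid in MeOH gives 4-(benzyloxy)benzaldehyde dimethyl acetal F6. Acetyl chloride converts it into 1-(benzyloxy)-4-[chloro(methoxy)methyl]benzene F7, which is used in the flask with 3 and i-Pr2NEt to give the mixed O-aryl O-methyl acetal F8. F8 and 15 with Me3SiOSO2CF3 (1.1 equiv, silylation of the more basic methoxy oxygen) and 2,6-di-tert-butyl-4-methylpyridine in CH2Cl2 at −78 °C should give 17 through the oxocarbenium triflate 16, and the route is rejoined at 17.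

Further compounds
F1 | step 7 | (Z)-2-(benzyloxy)ethenyl acetate | CC(=O)O/C=C\OCc1ccccc1
F2 | step 7 | rac-(2R,3R,4R)-4,7,8-tris(benzyloxy)-2-[4-(benzyloxy)phenyl]chroman-3-yl acetate (racemate, one enantiomer drawn) | c1ccc(COc2ccc([C@H]3Oc4c(ccc(OCc5ccccc5)c4OCc4ccccc4)[C@@H](OCc4ccccc4)[C@H]3OC(C)=O)cc2)cc1
F3 | step 7 | methyl N-acetyl-S-{(2R,3S,4S)-3-acetoxy-7,8-bis(benzyloxy)-2-[4-(benzyloxy)phenyl]chroman-4-yl}-L-cysteinate | c1ccc(COc2ccc([C@H]3Oc4c(ccc(OCc5ccccc5)c4OCc4ccccc4)[C@H](SC[C@H](NC(C)=O)C(=O)OC)[C@H]3OC(C)=O)cc2)cc1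
F4 | step 7 | methyl N-acetyl-S-{(2S,3R,4R)-3-acetoxy-7,8-bis(benzyloxy)-2-[4-(benzyloxy)phenyl]chroman-4-yl}-L-cysteinate | c1ccc(COc2ccc([C@@H]3Oc4c(ccc(OCc5ccccc5)c4OCc4ccccc4)[C@@H](SC[C@H](NC(C)=O)C(=O)OC)[C@@H]3OC(C)=O)cc2)cc1
F5 | step 10 | hexa-O-benzyl di-O-acetyl dimer with 4β-benzylsulfanyl in place of the lower 4β-acetoxy group of 24 (acetates on upper O3 and lower O3) | c1ccccc1COc1ccc([C@H]2Oc3c(ccc(OCc5ccccc5)c3OCc3ccccc3)[C@H](c3cc4c(c(OCc5ccccc5)c3OCc3ccccc3)O[C@H](c3ccc(OCc5ccccc5)cc3)[C@H](OC(C)=O)[C@H]4SCc3ccccc3)[C@H]2OC(C)=O)cc1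
F6 | step 3 | 4-(benzyloxy)benzaldehyde dimethyl acetal | COC(OC)c1ccc(OCc2ccccc2)cc1
F7 | step 3 | 1-(benzyloxy)-4-[chloro(methoxy)methyl]benzene (racemic, not isolated) | COC(Cl)c1ccc(OCc2ccccc2)cc1
F8 | step 3 | 1,2-bis(benzyloxy)-3-{[4-(benzyloxy)phenyl](methoxy)methoxy}benzene (racemic mixed acetal) | COC(Oc1cccc(OCc2ccccc2)c1OCc1ccccc1)c1ccc(OCc2ccccc2)cc1
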